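**Direct plan and its weak points**

A direct plan would grow the nona-ether two rings at a time by repeated SNAr of a two-ring phenol A1 onto ortho-fluorobenzaldehyde chain ends. It would reach the ten-ring hexa-aldehyde A2, turn the six formyl groups into hydroxyls by Dakin oxidation (hexaphenol A3) and then cleave twenty methyl ethers.
- Making A1 would be weak: its pentaoxygenated ring needs a long and partly unproven ring construction before any chain growth can start.
- The chain growth would be weak: four SNAr/acetal-unmasking cycles in a line, each pushing a phenoxide flanked by two oxygens onto a crowded aryl carbon.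
- The sixfold Dakin oxidation would be weak: the formyl groups serve only as activators, so it is a redox detour, and it exposes an electron-rich ten-ring polyether to excess peracid at the end.

**Retrosynthetic overview**

Rings are numbered 1 (2,4,6-trihydroxyphenyl end) to 10 (3,4,5-trihydroxyphenyl end). Rings 2, 4, 6, 8 and 10 are 1,2,3,5-tetraoxygenated, that is, aromatised triketides whose C4 (flanked by two OH) carries the ether oxygen to the next ring.
These five rings are therefore carried as 4-aryloxy-6-(aryloxymethyl)-2-pyranones (masked triketides, as in phloroglucinol biosynthesis). The crowded C4–O bond is first an alkyl aryl ether at the exocyclic CH2, and the C1–O bond a vinylogous ester at pyranone C4.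
Rings 1, 3, 5, 7 and 9 come from two commercial trimethoxyphenols. The key step then forms rings 2, 4, 6, 8 and 10 together from the pentakis-pyranone 20, by a new C–C bond between each lactone carbonyl carbon and its exocyclic OCH2 carbon.
No ether is made by SNAr on a benzene ring, there is no aldehyde/Dakin detour, the ten hydroxyls of the new rings appear unprotected, and 16 instead of 20 methyl ethers remain to be cleaved.

Key step: step 11

Assumption: 4-bromo-6-methyl-2H-pyran-2-one (1), 2,3,4-trimethoxyphenol (5) and 2,4,6-trimethoxyphenol (11) are taken as commercial; 1 is otherwise one step from 4-hydroxy-6-methyl-2-pyranone (Bu4NBr, P2O5).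

Shorthand in names:
- Ar = 2,4,6-trimethoxyphenyl.
- P = 2-oxo-2H-pyran-4,6-diyl, bound through O at C4 to the unit on its left and through its 6-CH2-O group to the unit on its right.
- B = 3,4,5-trimethoxy-1,2-phenylene, C1-O to the left and C2-O to the right.
- T = 3,5-dihydroxy-1,4-phenylene, C1-O to the left and C4-O to the right.
- T' = 3,5-dihydroxy-4-methoxyphenyl.

**Route**

Step 1
Reactants: 1 4-bromo-6-methyl-2H-pyran-2-one
Product: 3 4-bromo-6-(hydroxymethyl)-2H-pyran-2-one, via bromomethyl pyranone 2 (not isolated)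
Conditions: NBS (1.05 equiv), AIBN (5 mol%), PhCF3, 85 °C; filter, concentrate; then Ag2CO3 (0.6 equiv), acetone/H2O 5:1, rt, dark
Reagents that add atoms: water, O
Why: Wohl–Ziegler radical bromination takes the 6-methyl group (dienylic radical, as known for 4-methoxy-6-methyl-2-pyranone), and silver-assisted hydrolysis then exchanges only the sp3 bromide, because the vinylic C4–Br bond is inert to water when no free oxyanion is present.

Step 2
Reactants: 3 4-bromo-6-(hydroxymethyl)-2H-pyran-2-one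
Product: 4 4-bromo-6-(methoxymethyl)-2H-pyran-2-one
Conditions: MeI (5 equiv), Ag2O (1.5 equiv), CH2Cl2, rt, dark
Reagents that add atoms: iodomethane, CI
Why: Silver oxide-mediated O-methylation (Williamson-type etherification without a free alkoxide) caps the alcohol as the methyl ether that becomes the 4-oxygen of ring 10, and leaves the vinylogous acyl bromide at C4 for step 10.

Step 3
Reactants: 5 2,3,4-trimethoxyphenol
Product: 6 1,2,3-trimethoxy-4-(methoxymethoxy)benzene
Conditions: MOMCl (1.3 equiv), i-Pr2NEt (1.5 equiv), CH2Cl2, 0 °C to rt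
Reagents that add atoms: chloromethyl methyl ether, COCCl
Why: O-alkylation of the phenol with the chloromethyl ether gives the MOM acetal, which directs the ortho-lithiation of step 4 and masks the hindered oxygen O2 of rings 3, 5, 7 and 9.

Step 4
Reactants: 6 1,2,3-trimethoxy-4-(methoxymethoxy)benzene
Product: 9 2-(methoxymethoxy)-3,4,5-trimethoxyphenol, via aryllithium 7 (not isolated), via dimethyl arylboronate 8 (not isolated)
Conditions: n-BuLi (1.15 equiv), THF, −78 to 0 °C; B(OMe)3 (1.5 equiv), −78 °C to rt; then AcOH (1.5 equiv), 30% H2O2 (1.5 equiv), 0 °C to rt; Na2S2O3 wash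
Reagents that add atoms: hydrogen peroxide, OO
Why: Directed ortho-metalation puts lithium on the only free position ortho to the MOM ether, and borylation with oxidative C–B to C–O migration gives the phenol, so the two catechol oxygens are differentiated from the start (O1 free, O2 as MOM ether).

Step 5
Reactants: 9 2-(methoxymethoxy)-3,4,5-trimethoxyphenol; 3 4-bromo-6-(hydroxymethyl)-2H-pyran-2-one
Product: 10 4-bromo-6-{[2-(methoxymethoxy)-3,4,5-trimethoxyphenoxy]methyl}-2H-pyran-2-one
Conditions: PPh3 (1.3 equiv), DIAD (1.3 equiv), THF, 0 °C (betaine preformed); then 9 and 3, 0 °C to rt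
Reagents that add atoms: none
Why: Mitsunobu etherification joins the unhindered phenol O1 to the primary alcohol by SN2 at CH2 under neutral conditions, so the oxygen that will sit on the crowded C4 of rings 2, 4, 6 and 8 is attached to an unhindered sp3 carbon, and the C4–Br bond is kept because no free phenoxide is present.

Step 6
Reactants: 11 2,4,6-trimethoxyphenol; 10 4-bromo-6-{[2-(methoxymethoxy)-3,4,5-trimethoxyphenoxy]methyl}-2H-pyran-2-one
Product: 13 three-unit phenol Ar-O-P-CH2-O-B-OH, via MOM ether 12 (not isolated)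
Conditions: 10 (1.1 equiv), K2CO3 (2 equiv), MeCN, 40 °C; filter, concentrate; then HCl (0.3 M) in MeOH/THF 1:1, 0 °C to rt; NaHCO3 work-up
Reagents that add atoms: none
Why: Addition–elimination (vinylogous acyl substitution) of the di-ortho-substituted phenoxide at C4 of the 4-bromopyranone makes the ring 1–ring 2 ether oxygen at an unhindered sp2 carbon, and acid-catalysed transacetalisation in methanol then frees the next hindered phenol while methanol traps the methoxymethyl cation.

Step 7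
Reactants: 13 three-unit phenol Ar-O-P-CH2-O-B-OH; 10 4-bromo-6-{[2-(methoxymethoxy)-3,4,5-trimethoxyphenoxy]methyl}-2H-pyran-2-one
Product: 15 five-unit phenol Ar-O-(P-CH2-O-B-O)-P-CH2-O-B-OH, via five-unit MOM ether 14 (not isolated)
Conditions: 10 (1.15 equiv), K2CO3 (2 equiv), MeCN, 40 °C; filter, concentrate; then HCl (0.3 M) in MeOH/THF 1:1, 0 °C to rt; NaHCO3 work-up
Reagents that add atoms: none
Why: Same addition–elimination/MOM cleavage cycle; bromide at C4 is displaced far faster than the aryloxy group already on the first pyranone, so the existing vinylogous ester link is kept.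

Step 8
Reactants: 15 five-unit phenol Ar-O-(P-CH2-O-B-O)-P-CH2-O-B-OH; 10 4-bromo-6-{[2-(methoxymethoxy)-3,4,5-trimethoxyphenoxy]methyl}-2H-pyran-2-one
Product: 17 seven-unit phenol Ar-O-(P-CH2-O-B-O)2-P-CH2-O-B-OH, via seven-unit MOM ether 16 (not isolated)
Conditions: 10 (1.2 equiv), K2CO3 (2 equiv), MeCN, 40 °C; filter, concentrate; then HCl (0.3 M) in MeOH/THF 1:1, 0 °C to rt; NaHCO3 work-up
Reagents that add atoms: none
Why: Third addition–elimination/MOM cleavage cycle, adding the precursors of rings 6 and 7.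

Step 9
Reactants: 17 seven-unit phenol Ar-O-(P-CH2-O-B-O)2-P-CH2-O-B-OH; 10 4-bromo-6-{[2-(methoxymethoxy)-3,4,5-trimethoxyphenoxy]methyl}-2H-pyran-2-one
Product: 19 nine-unit phenol Ar-O-(P-CH2-O-B-O)3-P-CH2-O-B-OH, via nine-unit MOM ether 18 (not isolated)
Conditions: 10 (1.2 equiv), K2CO3 (2 equiv), MeCN, 40 °C; filter, concentrate; then HCl (0.3 M) in MeOH/THF 1:1, 0 °C to rt; NaHCO3 work-up
Reagents that add atoms: none
Why: Fourth addition–elimination/MOM cleavage cycle, adding the precursors of rings 8 and 9.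

Step 10
Reactants: 19 nine-unit phenol Ar-O-(P-CH2-O-B-O)3-P-CH2-O-B-OH; 4 4-bromo-6-(methoxymethyl)-2H-pyran-2-one
Product: 20 pentakis-pyranone Ar-O-(P-CH2-O-B-O)4-P-CH2-OMe
Conditions: 4 (1.5 equiv), K2CO3 (2 equiv), MeCN, 40 °C
Reagents that add atoms: none
Why: Final addition–elimination with the capped pyranone, which carries no masked phenol, completes the chain with all nine ether oxygens of the target in place.

Step 11
Reactants: 20 pentakis-pyranone Ar-O-(P-CH2-O-B-O)4-P-CH2-OMe
Product: 22 ten-ring decaphenol Ar-O-(T-O-B-O)4-T', via penta-pyranolate potassium salt 21 (not isolated)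
Conditions: KN(SiMe3)2 (6.5 equiv), 18-crown-6 (6.5 equiv), THF (5 mM), −78 °C, slow addition of 20 to the base; then 50 °C, 4 h; AcOH, 0 °C
Reagents that add atoms: none
Why: Proposed new method: the amide base removes a proton from each exocyclic OCH2 group (vinylogous to the lactone carbonyl, acidified by the aryloxy oxygen) to give 21, whose ester-enolate resonance form should expel the ring oxygen in an E1cB-type opening to a (Z)-dienylketene bearing an enolate at the former C6; the enolate carbon then closes onto the ketene carbon (6π electrocyclic closure, equal to a 6-enolendo-exo attack of carbon on C=O) and tautomerisation gives the 2,5-bis(aryloxy)resorcinol monoanion, five times over. The closest known reactions are the alkoxide-mediated conversion of 4-alkoxy-6-methyl-2-pyranones into 5-alkoxyresorcinols (lactone opening, then Claisen closure) and the dienylketene-to-phenol electrocyclisation of the Moore and Danheiser benzannulations; the alkoxide-free variant is proposed because methoxide would also substitute the vinylogous aryl ester at pyranone C4 and cut the chain. No stereocentre is formed. The step needs C- over O-acylation and retention of all ether oxygens: O-closure only regenerates the pyranolate and is reversible, C-closure is made irreversible by aromatisation, no external nucleophile is present to exchange an aryloxy group, and full deprotonation of all five pyranones before warming (together with high dilution) leaves no electrophilic lactone for intermolecular condensation.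

Step 12
Reactants: 22 ten-ring decaphenol Ar-O-(T-O-B-O)4-T'
Product: 23 CNP0255890.0
Conditions: BBr3 (50 equiv), CH2Cl2, −78 °C to rt, 24 h, Ar; MeOH then H2O at 0 °C; evaporation; reversed-phase chromatography, degassed H2O/MeCN (0.1% HCO2H), Ar
Reagents that add atoms: none
Why: Lewis-acid ether cleavage by BBr3 should remove the 16 aryl methyl ethers while the diaryl ethers stay intact; the product has no stereocentre.

**Compound list**

1 | 4-bromo-6-methyl-2H-pyran-2-one | CC1=CC(Br)=CC(=O)O1 | starting material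
2 | 4-bromo-6-(bromomethyl)-2H-pyran-2-one | BrCC1=CC(Br)=CC(=O)O1 | intermediate
3 | 4-bromo-6-(hydroxymethyl)-2H-pyran-2-one | OCC1=CC(Br)=CC(=O)O1 | intermediate
4 | 4-bromo-6-(methoxymethyl)-2H-pyran-2-one | COCC1=CC(Br)=CC(=O)O1 | intermediate
5 | 2,3,4-trimethoxyphenol | COc1ccc(O)c(OC)c1OC | starting material
6 | 1,2,3-trimethoxy-4-(methoxymethoxy)benzene | COCOc1ccc(OC)c(OC)c1OC | intermediate
7 | [2-(methoxymethoxy)-3,4,5-trimethoxyphenyl]lithium | [Li]c1cc(OC)c(OC)c(OC)c1OCOC | intermediate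
8 | dimethyl [2-(methoxymethoxy)-3,4,5-trimethoxyphenyl]boronate | COB(OC)c1cc(OC)c(OC)c(OC)c1OCOC | intermediate
9 | 2-(methoxymethoxy)-3,4,5-trimethoxyphenol | COCOc1c(O)cc(OC)c(OC)c1OC | intermediate
10 | 4-bromo-6-{[2-(methoxymethoxy)-3,4,5-trimethoxyphenoxy]methyl}-2H-pyran-2-one | COCOc1c(OCC2=CC(Br)=CC(=O)O2)cc(OC)c(OC)c1OC | intermediate
11 | 2,4,6-trimethoxyphenol | COc1cc(OC)c(O)c(OC)c1 | starting material
12 | 6-{[2-(methoxymethoxy)-3,4,5-trimethoxyphenoxy]methyl}-4-(2,4,6-trimethoxyphenoxy)-2H-pyran-2-one (MOM ether of 13) | COc1cc(OC)c(OC2=CC(=O)OC(COc3cc(OC)c(OC)c(OC)c3OCOC)=C2)c(OC)c1 | intermediate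
13 | 6-[(2-hydroxy-3,4,5-trimethoxyphenoxy)methyl]-4-(2,4,6-trimethoxyphenoxy)-2H-pyran-2-one (three-unit phenol Ar-O-P-CH2-O-B-OH) | COc1cc(OC)c(OC2=CC(=O)OC(COc3cc(OC)c(OC)c(OC)c3O)=C2)c(OC)c1 | intermediate
14 | five-unit MOM ether Ar-O-(P-CH2-O-B-O)-P-CH2-O-B-OMOM | COc1cc(OC)c(OC2=CC(=O)OC(COc3cc(OC)c(OC)c(OC)c3OC4=CC(=O)OC(COc5cc(OC)c(OC)c(OC)c5OCOC)=C4)=C2)c(OC)c1 | intermediate
15 | five-unit phenol Ar-O-(P-CH2-O-B-O)-P-CH2-O-B-OH | COc1cc(OC)c(OC2=CC(=O)OC(COc3cc(OC)c(OC)c(OC)c3OC4=CC(=O)OC(COc5cc(OC)c(OC)c(OC)c5O)=C4)=C2)c(OC)c1 | intermediate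
16 | seven-unit MOM ether Ar-O-(P-CH2-O-B-O)2-P-CH2-O-B-OMOM | COc1cc(OC)c(OC2=CC(=O)OC(COc3cc(OC)c(OC)c(OC)c3OC4=CC(=O)OC(COc5cc(OC)c(OC)c(OC)c5OC6=CC(=O)OC(COc7cc(OC)c(OC)c(OC)c7OCOC)=C6)=C4)=C2)c(OC)c1 | intermediate
17 | seven-unit phenol Ar-O-(P-CH2-O-B-O)2-P-CH2-O-B-OH | COc1cc(OC)c(OC2=CC(=O)OC(COc3cc(OC)c(OC)c(OC)c3OC4=CC(=O)OC(COc5cc(OC)c(OC)c(OC)c5OC6=CC(=O)OC(COc7cc(OC)c(OC)c(OC)c7O)=C6)=C4)=C2)c(OC)c1 | intermediate
18 | nine-unit MOM ether Ar-O-(P-CH2-O-B-O)3-P-CH2-O-B-OMOM | COc1cc(OC)c(OC2=CC(=O)OC(COc3cc(OC)c(OC)c(OC)c3OC4=CC(=O)OC(COc5cc(OC)c(OC)c(OC)c5OC6=CC(=O)OC(COc7cc(OC)c(OC)c(OC)c7OC8=CC(=O)OC(COc9cc(OC)c(OC)c(OC)c9OCOC)=C8)=C6)=C4)=C2)c(OC)c1 | intermediate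
19 | nine-unit phenol Ar-O-(P-CH2-O-B-O)3-P-CH2-O-B-OH | COc1cc(OC)c(OC2=CC(=O)OC(COc3cc(OC)c(OC)c(OC)c3OC4=CC(=O)OC(COc5cc(OC)c(OC)c(OC)c5OC6=CC(=O)OC(COc7cc(OC)c(OC)c(OC)c7OC8=CC(=O)OC(COc9cc(OC)c(OC)c(OC)c9O)=C8)=C6)=C4)=C2)c(OC)c1 | intermediate
20 | pentakis-pyranone Ar-O-(P-CH2-O-B-O)4-P-CH2-OMe (five 4-aryloxy-6-(oxymethyl)-2-pyranones alternating with the aryl rings 1, 3, 5, 7, 9) | COc1cc(OC)c(OC2=CC(=O)OC(COc3cc(OC)c(OC)c(OC)c3OC4=CC(=O)OC(COc5cc(OC)c(OC)c(OC)c5OC6=CC(=O)OC(COc7cc(OC)c(OC)c(OC)c7OC8=CC(=O)OC(COc9cc(OC)c(OC)c(OC)c9OC%10=CC(=O)OC(COC)=C%10)=C8)=C6)=C4)=C2)c(OC)c1 | intermediate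
21 | pentapotassium salt of 20, deprotonated at each of the five exocyclic OCH2 carbons | [K+].[K+].[K+].[K+].[K+].COc1cc(OC)c(OC2=CC(=O)OC([CH-]Oc3cc(OC)c(OC)c(OC)c3OC4=CC(=O)OC([CH-]Oc5cc(OC)c(OC)c(OC)c5OC6=CC(=O)OC([CH-]Oc7cc(OC)c(OC)c(OC)c7OC8=CC(=O)OC([CH-]Oc9cc(OC)c(OC)c(OC)c9OC%10=CC(=O)OC([CH-]OC)=C%10)=C8)=C6)=C4)=C2)c(OC)c1 | intermediate
22 | ten-ring decaphenol Ar-O-(T-O-B-O)4-T' (rings 2, 4, 6, 8 as 3,5-dihydroxy-1,4-phenylene, ring 10 as 3,5-dihydroxy-4-methoxyphenyl; 16 OMe, 10 OH) | COc1cc(OC)c(Oc2cc(O)c(Oc3cc(OC)c(OC)c(OC)c3Oc4cc(O)c(Oc5cc(OC)c(OC)c(OC)c5Oc6cc(O)c(Oc7cc(OC)c(OC)c(OC)c7Oc8cc(O)c(Oc9cc(OC)c(OC)c(OC)c9Oc%10cc(O)c(OC)c(O)c%10)c(O)c8)c(O)c6)c(O)c4)c(O)c2)c(OC)c1 | intermediate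
23 | CNP0255890.0 (ten rings, nine diaryl ethers, 26 OH; achiral) | Oc1cc(O)c(Oc2cc(O)c(Oc3cc(O)c(O)c(O)c3Oc3cc(O)c(Oc4cc(O)c(O)c(O)c4Oc4cc(O)c(Oc5cc(O)c(O)c(O)c5Oc5cc(O)c(Oc6cc(O)c(O)c(O)c6Oc6cc(O)c(O)c(O)c6)c(O)c5)c(O)c4)c(O)c3)c(O)c2)c(O)c1 | target

**Step count and risks**

Total steps: 12. Longest linear sequence: 10 steps (5 → 6 → 9 → 10 → 13 → 15 → 17 → 19 → 20 → 22 → 23).

Steps most likely to fail:

1. Step 11 (Proposed new method). The penta-pyranolate may be too stabilised to open, so that 20 is recovered after the quench, or a carbanion may add to a neighbouring pyranone that is not yet deprotonated. The fallback uses known chemistry and sets out from 20. The five enol lactones are opened with NaOMe (5.5 equiv, MeOH/THF, −20 °C, short contact) to the acyclic pentakis(methyl (E)-3-aryloxy-5-oxohex-2-enoate) F1 (not isolated). Methanol is removed in the cold, and the five rings are closed by Dieckmann-type Claisen condensation with KOt-Bu in t-BuOH/THF at 40 °C, which comes back to the route at 22. This is the stepwise form of the known alkoxide conversion of 4-alkoxy-6-methyl-2-pyranones into 5-alkoxyresorcinols. It is kept as the fallback because methoxide can also exchange the aryloxy groups at pyranone C4.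

2. Step 9 (the same process threatens steps 7, 8 and 10 to a smaller degree). As the chain grows, the hindered phenoxide meets more vinylogous aryl ester links. It may attack pyranone C4 of a link already made (transetherification, chain scission or scrambling), or add to C6 of the neighbouring pyranone, instead of displacing bromide from 10. The fallback is a convergent five-plus-five union that sets out from 10, 4 and 15. MOM cleavage of 10 (HCl, MeOH/THF) gives the bromo phenol 4-bromo-6-[(2-hydroxy-3,4,5-trimethoxyphenoxy)methyl]-2H-pyran-2-one F2, which is stable while neutral. Slow addition of F2 to excess 4 (5 equiv, K2CO3, MeCN) gives the three-unit bromide F3; the excess electrophile suppresses self-condensation of F2. The same operation with F2 and excess F3 (surplus recovered) gives the five-unit bromide F4. Addition–elimination of 15 on F4 comes back to the route at 20. The longest phenoxide then exposed to base carries two vinylogous ester links instead of four.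

3. Step 12. Cleavage of 16 methyl ethers may stop at partly methylated congeners that are hard to separate, and the free 26-fold phenol may be lost by air oxidation and irreversible adsorption during isolation. The fallback changes the isolation and sets out from 22. After the BBr3 reaction and methanol quench, the crude polyphenol is acetylated (Ac2O, pyridine, DMAP) to the hexacosaacetate F5, which is stable and can be purified on silica away from under-demethylated material. Acid-catalysed methanolysis (HCl in degassed MeOH, Ar) then releases 23 without a phenoxide ever being formed.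

Further compounds
F1 | step 11 | acyclic pentakis(methyl ester): each pyranone of 20 opened to a methyl (E)-3-aryloxy-5-oxo-6-oxyhex-2-enoate unit | COc1cc(OC)c(O/C(=C/C(=O)OC)CC(=O)COc2cc(OC)c(OC)c(OC)c2O/C(=C/C(=O)OC)CC(=O)COc3cc(OC)c(OC)c(OC)c3O/C(=C/C(=O)OC)CC(=O)COc4cc(OC)c(OC)c(OC)c4O/C(=C/C(=O)OC)CC(=O)COc5cc(OC)c(OC)c(OC)c5O/C(=C/C(=O)OC)CC(=O)COC)c(OC)c1
F2 | step 9 | 4-bromo-6-[(2-hydroxy-3,4,5-trimethoxyphenoxy)methyl]-2H-pyran-2-one | Oc1c(OCC2=CC(Br)=CC(=O)O2)cc(OC)c(OC)c1OC
F3 | step 9 | three-unit bromide Br-P-CH2-O-B-O-P-CH2-OMe: 4-bromo-6-[(2-{[6-(methoxymethyl)-2-oxo-2H-pyran-4-yl]oxy}-3,4,5-trimethoxyphenoxy)methyl]-2H-pyran-2-one | BrC1=CC(=O)OC(COc2cc(OC)c(OC)c(OC)c2OC3=CC(=O)OC(COC)=C3)=C1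
F4 | step 9 | five-unit bromide Br-P-CH2-O-B-O-P-CH2-O-B-O-P-CH2-OMe | BrC1=CC(=O)OC(COc2cc(OC)c(OC)c(OC)c2OC3=CC(=O)OC(COc4cc(OC)c(OC)c(OC)c4OC5=CC(=O)OC(COC)=C5)=C3)=C1
F5 | step 12 | hexacosaacetate of 23 (all 26 OH as acetates) | CC(=O)Oc1cc(OC(C)=O)c(Oc2cc(OC(C)=O)c(Oc3cc(OC(C)=O)c(OC(C)=O)c(OC(C)=O)c3Oc3cc(OC(C)=O)c(Oc4cc(OC(C)=O)c(OC(C)=O)c(OC(C)=O)c4Oc4cc(OC(C)=O)c(Oc5cc(OC(C)=O)c(OC(C)=O)c(OC(C)=O)c5Oc5cc(OC(C)=O)c(Oc6cc(OC(C)=O)c(OC(C)=O)c(OC(C)=O)c6Oc6cc(OC(C)=O)c(OC(C)=O)c(OC(C)=O)c6)c(OC(C)=O)c5)c(OC(C)=O)c4)c(OC(C)=O)c3)c(OC(C)=O)c2)c(OC(C)=O)c1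
A1 | direct plan | 2-[3-(dimethoxymethyl)-4-fluoro-5-methoxyphenoxy]-3,4,5-trimethoxyphenol | Oc1cc(OC)c(OC)c(OC)c1Oc1cc(OC)c(F)c(C(OC)OC)c1
A2 | direct plan | ten-ring hexa-aldehyde (CHO on rings 1, 2, 4, 6, 8, 10; 20 OMe) | COc1cc(C=O)cc(OC)c1Oc1cc(OC)c(Oc2cc(OC)c(OC)c(OC)c2Oc2cc(OC)c(Oc3cc(OC)c(OC)c(OC)c3Oc3cc(OC)c(Oc4cc(OC)c(OC)c(OC)c4Oc4cc(OC)c(Oc5cc(OC)c(OC)c(OC)c5Oc5cc(OC)c(OC)c(C=O)c5)c(C=O)c4)c(C=O)c3)c(C=O)c2)c(C=O)c1
A3 | direct plan | ten-ring hexaphenol (each CHO of A2 replaced by OH; 20 OMe) | COc1cc(O)cc(OC)c1Oc1cc(OC)c(Oc2cc(OC)c(OC)c(OC)c2Oc2cc(OC)c(Oc3cc(OC)c(OC)c(OC)c3Oc3cc(OC)c(Oc4cc(OC)c(OC)c(OC)c4Oc4cc(OC)c(Oc5cc(OC)c(OC)c(OC)c5Oc5cc(OC)c(OC)c(O)c5)c(O)c4)c(O)c3)c(O)c2)c(O)c1
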